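## Analysis of the target

Compound 20 consists of two hexasubstituted benzene rings joined by a single methylene carbon. Ring A is an acylphloroglucinol: A1 carries the 2-methylbutanoyl group, A2 and A6 free hydroxyls, A3 a methyl, A4 a methoxy group and A5 the bridge. Ring B is the benzene ring of a 2,2-dimethylchroman-4-one with hydroxyls on C5 and C7, a methyl on C6 and the bridge on C8. The only stereocentre is the (R)-configured α-carbon of the aryl ketone; it is isolated, so there is no relative stereochemistry to control, but it is enolisable and must be brought in intact and spared by every later step. The sensitive elements are this stereocentre, the diarylmethane link (a reversible Friedel–Crafts bond that can scramble to symmetrical dimers), the electron-rich phenols, and the pyranone, which can open by a retro-oxa-Michael reaction. The difficulty is regiochemical: ring B must have its ring oxygen para to the C6 methyl (a 6-methyl, not an 8-methyl chromanone), ring A must be methylated on one of three hydroxyls, and the bridge must join two different phenols without homodimers. The plan rests on one feature: the C4a–C8a bond of ring B is also the enone double bond of a 2,2-dimethyl-2,3-dihydropyran-4-one, and C5–C6–C7–C8, oxygenated at C5 and C7 and methylated at C6, is the chain C1–C4 of a 2-methyl-3-oxo ester. Ring B can therefore be grown onto a heterocycle in which O1 is already in place.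

## Retrosynthetic reasoning

**Bridge (A5–CH2).** The bond between the methylene carbon and A5 of 20 is cut, not the bond to C8. Ring A ketone 18 has exactly one unsubstituted ring carbon (A5), so it can only react there as a nucleophile. Ring B can carry the one-carbon unit from its own construction as a benzylic ether (13), which ionises to the ortho-quinone methide 19. Because ring B has no free ring carbon, 19 cannot condense with its own precursor, and the coupling is a cross-coupling by design. The forward reaction must ionise one benzylic C–O bond under conditions that neither enolise the ketone of 18 nor reverse the new aryl–CH2 bond.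

**Ring A ketone (O-methyl and aryl–acyl bonds).** Compound 18 is traced to triol ketone 17 by removing the A4 methyl. The hydroxyl para to the carbonyl is the most acidic and the least hydrogen-bonded, so it can be addressed selectively. Compound 17 is cut at the aryl–carbonyl bond to the symmetrical triol 15 and acid chloride 16, made from acid 14. The two free carbons of 15 are equivalent, so acylation has no regiochemical choice, and the stereocentre is bought with 14 and not made.

**Ring B (C8–C8a and C4a–C5), the key disconnection.** Chromanone 13 is cut at C8–C8a and C4a–C5, giving diene 4 and bromoenone 9. This places the heterocyclic oxygen, the gem-dimethyl group and the C4 ketone in the two-carbon partner, and all three oxygen-bearing or methyl-bearing carbons plus the latent bridge carbon in the four-carbon partner. Cutting elsewhere (at O1–C2 or C4–C4a) would return to annulation of a methylphloroglucinol, where two hydroxyls compete. The forward reaction must join the nucleophilic terminus of 4 to the β-carbon of 9 and the ketene acetal carbon to the bromine-bearing carbon (adduct 10). It must then remove the C5 methoxy and silyl groups (11), dehydrobrominate across C4a–C8a and tautomerise (12, then 13). No oxidant is needed because the bromine supplies the missing unsaturation.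

**Diene 4.** The two silyl enol ether bonds are removed in turn (4 to 3, 3 to 2). Keto ester 2 is cut at C4–C5 to the dianion of 1 and an alkoxymethyl halide. This makes the future bridge carbon part of the diene at the cost of one alkylation.

**Bromoenone 9.** The C–Br bond is removed by way of dibromide 8 to dihydropyranone 7. The ring is opened at O1–C6 to hydroxy enone 6, and 6 is cut at C2–C3 by a retro-aldol to methoxy enone 5 and the simple ketone that supplies C2 and its two methyl groups. Each step is a standard operation on a small molecule, so the risk is concentrated in the union of 4 and 9.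

## Alternatives that were turned down

**Alternative 1:** The pyran ring is cut at C4a–C4 and O1–C2 through a chromene. The bridged dimer is first assembled with ring B as an open phloroglucinol whose C8a oxygen bears a 1,1-dimethylpropargyl group (A2). Heating should cause the aryl propargyl ether Claisen sequence: a (3,3) shift to the only free ortho carbon C4a, enolisation, a 1,5-hydrogen shift and a 6π oxa-electrocyclisation, giving chromene A1.
- For: the reaction type is very well established on phloroglucinol ethers, and the ether oxygen decides which oxygen becomes O1. On precedent for the ring-forming event this route is stronger than the chosen one, and on the 6-methyl/8-methyl question it is equal.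
- Against: A1 is at the wrong oxidation level. C3=C4 must be turned into the C4 ketone by hydration with oxygen at C4 and oxidation, two or three steps on a molecule that already holds the reversible bridge, the epimerisable stereocentre and several phenols.
- Against: A2 needs one phenol out of several to be etherified with a tertiary propargyl group, which costs protecting-group steps (the two methoxymethyl ethers), and the cascade needs temperatures at which the bridge may scramble.
- Comparison: the chosen strategy delivers C4 as a ketone directly and completes ring B before the bridge and the stereocentre exist. The endgame after its key step is one step; here it would be four or five.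

**Alternative 2:** Ring B is cut at C8a–O1 and C4a–C4. Fluoride generates an aryne from silylaryl triflate A4 in the presence of 3,3-dimethylacrylic acid A5. The carboxylate oxygen adds to C8a, the aryl anion at C4a takes the acyl carbon, and the resulting ortho-hydroxyaryl enone closes O1–C2 by oxa-Michael addition to give chromanone A3.
- For: one operation installs the ketone, the gem-dimethyl carbon and O1. The inductive effect of the C5 methoxymethoxy group should direct the oxygen nucleophile to the distal aryne carbon C8a, so on regiochemistry it is as good as the chosen route.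
- Against: A4 must be made from 15 in several steps (differentiation of the hydroxyl para to the methyl, ortho-silylation, triflation). The acyl transfer competes with simple protonation of the aryl anion. A3 has hydrogen at C8, so the bridge carbon still needs a separate step, and two protecting groups must be removed.
- Comparison: the chosen strategy reaches both partners of its key step in three steps each, needs no protecting group on ring B and installs the C8 handle during ring construction. Its ring-forming step has weaker precedent than the aryne insertion.

**Alternative 3:** Ring A is built instead of ring B, cutting A3–A4, A1–A2 and A4–A5. Cyclobutenone A7, which carries the chromanone-methyl substituent, is heated with siloxyalkyne A8. Ring opening to a vinylketene, (2+2) addition to the ynol ether, a second ring opening and 6π closure should give phenol A6, with a free hydroxyl at A4, a silyl ether at A2 and an ethyl ether at A6.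
- For: the hydroxyl to be methylated is the only free one, so O-methylation is controlled by construction. On this point it is stronger than the chosen route, which relies on an acidity difference. The stereocentre could also be introduced last.
- Against: A6 has hydrogen at A1, so the (R)-acyl group would have to be introduced by Friedel–Crafts acylation on the complete dimer, the conditions most likely to scramble the bridge and racemise the new ketone.
- Against: the A6 ethyl ether must be cleaved beside the wanted A4 methyl ether, for which no selective reagent exists.
- Against: A7 already requires a C8-functionalised chromanone, so the regiochemical problem of ring B is left unsolved.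
- Comparison: the chosen strategy spends its construction on ring B, where the regiochemistry is hardest, and obtains ring A in two classical steps. At least five steps would follow the key step of this alternative.

Key step: step 7

Remark on the chemistry: acid 14 is assumed to be purchasable as the single (R) enantiomer. Compounds 8, 10 and 11 are racemic, and 3 and 4 may form as geometric mixtures at the ester-side double bond; none of this stereochemistry reaches the target.

## Route

Step 1
Reactants: 1 methyl 2-methyl-3-oxobutanoate (racemic)
Product: 2 methyl 5-(benzyloxy)-2-methyl-3-oxopentanoate (racemic)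
Conditions: NaH, THF, 0 °C; n-BuLi, 0 °C; BnOCH2Cl, −78 → 0 °C; 1 M HCl
Reagents that add atoms: benzyl chloromethyl ether, ClCOCc1ccccc1
Why: Alkylation of a β-keto ester dianion: the second deprotonation creates the more basic carbanion at the terminal methyl (γ-carbon), which attacks the α-chloro ether, while C2 remains masked as the enolate and is not alkylated.

Step 2
Reactants: 2 methyl 5-(benzyloxy)-2-methyl-3-oxopentanoate
Product: 3 methyl (Z)-5-(benzyloxy)-2-methyl-3-(trimethylsilyloxy)pent-2-enoate
Conditions: Me3SiCl, Et3N, PhMe, rt
Reagents that add atoms: chlorotrimethylsilane, C[Si](C)(C)Cl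
Why: O-silylation of the β-keto ester under amine base gives the conjugated silyl enol ether, driven by precipitation of the amine hydrochloride; the base is too weak to expel the β-benzyloxy group.

Step 3
Reactants: 3 methyl (Z)-5-(benzyloxy)-2-methyl-3-(trimethylsilyloxy)pent-2-enoate
Product: 4 (1E,3Z)-5-(benzyloxy)-1-methoxy-2-methyl-1,3-bis(trimethylsilyloxy)penta-1,3-diene
Conditions: LiN(i-Pr)2, THF, −78 °C; Me3SiCl, −78 °C → rt; hexane, filtration
Reagents that add atoms: chlorotrimethylsilane, C[Si](C)(C)Cl
Why: Kinetic γ-deprotonation of the β-silyloxy enoate gives the extended dienolate, which is silylated on oxygen (the standard second stage in making 1-alkoxy-1,3-bis(silyloxy)dienes); the C4 substituent is expected trans to C2 across C3=C4, which places it on the outside of the s-cis diene. Low temperature and fast silyl trapping should suppress E1cB loss of benzyloxide.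

Step 4
Reactants: 5 (E)-4-methoxybut-3-en-2-one
Product: 6 (E)-5-hydroxy-1-methoxy-5-methylhex-1-en-3-one
Conditions: LiN(SiMe3)2, THF, −78 °C; acetone; AcOH, −78 °C
Reagents that add atoms: acetone, CC(C)=O
Why: Directed aldol addition: the methyl ketone is the only enolisable position of 5, and its lithium enolate adds to the ketone; the cold quench prevents retro-aldol of the tertiary aldolate.

Step 5
Reactants: 6 (E)-5-hydroxy-1-methoxy-5-methylhex-1-en-3-one
Product: 7 2,2-dimethyl-2,3-dihydro-4H-pyran-4-one
Conditions: CF3CO2H (cat.), CH2Cl2, 0 °C → rt
Reagents that add atoms: none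
Why: Acid-catalysed 6-endo oxa-Michael addition of the tertiary hydroxyl to the β-methoxy enone, followed by loss of methanol (addition–elimination), is the standard route to 2,3-dihydro-4H-pyran-4-ones.

Step 6
Reactants: 7 2,2-dimethyl-2,3-dihydro-4H-pyran-4-one
Product: 9 5-bromo-2,2-dimethyl-2,3-dihydro-4H-pyran-4-one, via trans-5,6-dibromide 8 (not isolated)
Conditions: Br2, CH2Cl2, 0 °C; Et3N, 0 °C → rt
Reagents that add atoms: bromine, BrBr
Why: Bromine adds to the enol ether double bond with electrophilic attack at C5, and Et3N removes HBr from the labile anomeric bromide 8 to restore the enone: the usual α-bromination of enones and vinylogous esters.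

Step 7
Reactants: 4 (1E,3Z)-5-(benzyloxy)-1-methoxy-2-methyl-1,3-bis(trimethylsilyloxy)penta-1,3-diene; 9 5-bromo-2,2-dimethyl-2,3-dihydro-4H-pyran-4-one
Product: 13 8-[(benzyloxy)methyl]-5,7-dihydroxy-2,2,6-trimethylchroman-4-one, via cis-fused bromo cycloadduct 10 (not isolated), via bromo enedione 11 (not isolated), via 7-O-silyl chromanone 12 (not isolated)
Conditions: 4 (2 equiv), PhMe, 110 °C, sealed tube; DBU, 0 °C → rt; AcOH, THF–H2O, rt
Reagents that add atoms: none
Why: Diene 4 is a strongly polarised 1,1,3-trioxygenated butadiene with its largest HOMO coefficient on C4, and 9 is an enone whose β-carbon C6 is the electrophilic end, so the two should combine in a highly asynchronous [4+2] cycloaddition (at the limit a Mukaiyama–Michael addition followed by closure of the α-bromo silyl enol ether onto the silyl oxocarbenium ion) that forms C8–C8a first and C4a–C5 second and gives cis-fused 10. The closest known reaction type is the cycloaddition–aromatisation of 1-alkoxy-1,3-bis(silyloxy)butadienes with α-halo enones, α-halo lactones and haloquinones, in which the halo alkene acts as an alkyne equivalent and a resorcinol results. Ring B is closed by this intermolecular [4+2] event itself, a six-membered carbocycle from a four-carbon and a two-carbon unit, so no separate cyclisation is involved. In 10 the mixed ketal at C5 is ionised with the help of the C6=C7 enol ether and sheds MeOSiMe3 to give 11, whose tertiary bromide at C4a, now α to two carbonyls, has a single β-hydrogen (C8a–H), so DBU should remove HBr across C4a–C8a as in the dehydrobromination of 2-bromo-1,3-dicarbonyl compounds. The cross-conjugated dienone that results is the keto tautomer of a phenol and shifts its C8 hydrogen to oxygen to give 12, and aqueous AcOH cleaves the aryl silyl ether to 13 without ionising the benzylic ether. No surviving stereocentre is created, since all four sp3 centres of 10 are erased, and endo/exo and facial selectivity are therefore irrelevant. The selectivity needed is regiochemical (C4 of the diene to C6 of 9, not to C5); it is secured by the matched polarity of the partners and reinforced by bromine, which lowers the LUMO and marks the α-carbon as the partner of the ketene acetal carbon, while the (3Z) geometry of 4 keeps the benzyloxymethyl group outside the s-cis diene. The base is added before any water so that C7 is still a silyl enol ether while HBr is lost, which denies the retro-oxa-Michael opening of the pyranone that a free C7 ketone would allow.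

Step 8
Reactants: 14 (R)-2-methylbutanoic acid; 15 2-methylphloroglucinol (2-methylbenzene-1,3,5-triol)
Product: 17 (R)-2-methyl-1-(2,4,6-trihydroxy-3-methylphenyl)butan-1-one, via (R)-2-methylbutanoyl chloride 16 (not isolated)
Conditions: 14, (COCl)2, DMF (cat.), CH2Cl2, 0 °C → rt; then 15, AlCl3, CH2Cl2–PhNO2, 0 °C → rt; aq. HCl
Reagents that add atoms: none
Why: Oxalyl chloride with catalytic DMF forms the acid chloride without touching the α-stereocentre, and Friedel–Crafts C-acylation of symmetrical 15 can give only one regioisomer; the AlCl3 chelate of the product resists a second acylation. The stereocentre comes from 14, and the low temperature and high nucleophilicity of 15 should keep the acylium ion too short-lived to enolise.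

Step 9
Reactants: 17 (R)-2-methyl-1-(2,4,6-trihydroxy-3-methylphenyl)butan-1-one
Product: 18 (R)-1-(2,6-dihydroxy-4-methoxy-3-methylphenyl)-2-methylbutan-1-one
Conditions: Me2SO4 (1.0 equiv), K2CO3 (1.0 equiv), acetone, rt
Reagents that add atoms: dimethyl sulfate, COS(=O)(=O)OC
Why: Williamson etherification under acidity control: with one equivalent of K2CO3 the hydroxyl para to the carbonyl, the most acidic and the one least engaged in hydrogen bonding to the ketone, is ionised and methylated. The phenoxide-bearing ketone does not enolise, so the stereocentre should be safe.

Step 10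
Reactants: 13 8-[(benzyloxy)methyl]-5,7-dihydroxy-2,2,6-trimethylchroman-4-one; 18 (R)-1-(2,6-dihydroxy-4-methoxy-3-methylphenyl)-2-methylbutan-1-one
Product: 20 (R)-1-{3-[(5,7-dihydroxy-2,2,6-trimethyl-4-oxochroman-8-yl)methyl]-2,6-dihydroxy-4-methoxy-5-methylphenyl}-2-methylbutan-1-one, via ortho-quinone methide 19 (not isolated)
Conditions: 18 (1.5 equiv), CF3CO2H, CH2Cl2, 0 °C → rt
Reagents that add atoms: none
Why: Acid ionises the benzylic ether at C8, where the cation is stabilised by O1 and the C5 and C7 hydroxyls (the protonated form of 19), and the only free carbon of 18, A5, traps it in a Friedel–Crafts alkylation, the standard construction of methylene-bridged acylphloroglucinols from a benzylic electrophile and a phenol. Ring B has no free ring carbon and cannot self-condense, and excess 18 should outcompete the reversible O-alkylation; the mild Brønsted acid should not enolise the ketone.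

## Compound list

1 | methyl 2-methyl-3-oxobutanoate (racemic) | COC(=O)C(C)C(C)=O | starting material
2 | methyl 5-(benzyloxy)-2-methyl-3-oxopentanoate (racemic) | COC(=O)C(C)C(=O)CCOCc1ccccc1 | intermediate
3 | methyl (Z)-5-(benzyloxy)-2-methyl-3-(trimethylsilyloxy)pent-2-enoate | COC(=O)/C(C)=C(\O[Si](C)(C)C)CCOCc1ccccc1 | intermediate
4 | (1E,3Z)-5-(benzyloxy)-1-methoxy-2-methyl-1,3-bis(trimethylsilyloxy)penta-1,3-diene | CO/C(O[Si](C)(C)C)=C(/C)\C(O[Si](C)(C)C)=C\COCc1ccccc1 | intermediate
5 | (E)-4-methoxybut-3-en-2-one | CO/C=C/C(C)=O | starting material
6 | (E)-5-hydroxy-1-methoxy-5-methylhex-1-en-3-one | CO/C=C/C(=O)CC(C)(C)O | intermediate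
7 | 2,2-dimethyl-2,3-dihydro-4H-pyran-4-one | CC1(C)CC(=O)C=CO1 | intermediate
8 | trans-5,6-dibromo-2,2-dimethyltetrahydro-4H-pyran-4-one (racemic, one enantiomer drawn; not isolated) | CC1(C)CC(=O)[C@@H](Br)[C@H](Br)O1 | intermediate
9 | 5-bromo-2,2-dimethyl-2,3-dihydro-4H-pyran-4-one | CC1(C)CC(=O)C(Br)=CO1 | intermediate
10 | 8-[(benzyloxy)methyl]-4a-bromo-5-methoxy-2,2,6-trimethyl-5,7-bis(trimethylsilyloxy)-2,3,4a,5,8,8a-hexahydro-4H-chromen-4-one (racemic, cis ring fusion, C5 and C8 as mixtures; not isolated) | CC1(C)CC(=O)[C@@]2(Br)C(OC)(O[Si](C)(C)C)C(C)=C(O[Si](C)(C)C)C(COCc3ccccc3)[C@H]2O1 | intermediate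
11 | 8-[(benzyloxy)methyl]-4a-bromo-2,2,6-trimethyl-7-(trimethylsilyloxy)-2,3,8,8a-tetrahydro-4H-chromene-4,5(4aH)-dione (racemic, cis ring fusion; not isolated) | CC1(C)CC(=O)[C@@]2(Br)C(=O)C(C)=C(O[Si](C)(C)C)C(COCc3ccccc3)[C@H]2O1 | intermediate
12 | 8-[(benzyloxy)methyl]-5-hydroxy-2,2,6-trimethyl-7-(trimethylsilyloxy)chroman-4-one (not isolated) | Cc1c(O[Si](C)(C)C)c(COCc2ccccc2)c2OC(C)(C)CC(=O)c2c1O | intermediate
13 | 8-[(benzyloxy)methyl]-5,7-dihydroxy-2,2,6-trimethylchroman-4-one | Cc1c(O)c(COCc2ccccc2)c2OC(C)(C)CC(=O)c2c1O | intermediate
14 | (R)-2-methylbutanoic acid | CC[C@@H](C)C(=O)O | starting material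
15 | 2-methylphloroglucinol (2-methylbenzene-1,3,5-triol) | Cc1c(O)cc(O)cc1O | starting material
16 | (R)-2-methylbutanoyl chloride (not isolated) | CC[C@@H](C)C(Cl)=O | intermediate
17 | (R)-2-methyl-1-(2,4,6-trihydroxy-3-methylphenyl)butan-1-one | CC[C@@H](C)C(=O)c1c(O)c(C)c(O)cc1O | intermediate
18 | (R)-1-(2,6-dihydroxy-4-methoxy-3-methylphenyl)-2-methylbutan-1-one | CC[C@@H](C)C(=O)c1c(O)c(C)c(OC)cc1O | intermediate
19 | 5-hydroxy-2,2,6-trimethyl-8-methylidene-2,3-dihydro-4H-chromene-4,7(8H)-dione (ortho-quinone methide; not isolated) | C=C1C(=O)C(C)=C(O)C2=C1OC(C)(C)CC2=O | intermediate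
20 | (R)-1-{3-[(5,7-dihydroxy-2,2,6-trimethyl-4-oxochroman-8-yl)methyl]-2,6-dihydroxy-4-methoxy-5-methylphenyl}-2-methylbutan-1-one | CC[C@@H](C)C(=O)c1c(O)c(C)c(OC)c(Cc2c(O)c(C)c(O)c3c2OC(C)(C)CC3=O)c1O | target

## Step count and the least certain steps

Total: 10 steps. Longest linear sequence: 5 steps (1 → 2 → 3 → 4 → 13 → 20; the dienophile branch 5 → 6 → 7 → 9 → 13 → 20 is equally long).

**Step 7 (key step).** Two processes may fail.
- The cycloaddition may stall or stop at the open-chain Michael stage. The second bond joins two fully substituted carbons (the ketene acetal carbon and the bromine-bearing carbon), and the dienophile is a donor-substituted enone.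
- The dehydrobromination may be slow. The C8a hydrogen is not acidic and is cis to bromine on the ring fusion, so no antiperiplanar arrangement exists. Halophilic debromination by the base, or ring opening of the pyranone followed by loss of positive bromine, could then take over and leave material that cannot aromatise.
- Fallback, from 7, returning at 12: the leaving group is changed to one that eliminates thermally with a cis hydrogen. Sulfenylation of 7 at C5 with PhSCl and Et3N gives 2,2-dimethyl-5-(phenylsulfanyl)-2,3-dihydro-4H-pyran-4-one F1. Oxidation with one equivalent of mCPBA gives 2,2-dimethyl-5-(phenylsulfinyl)-2,3-dihydro-4H-pyran-4-one F2, a more strongly activated dienophile. Heating F2 with 4 should give the cis-fused 4a-phenylsulfinyl analogue of 10, 8-[(benzyloxy)methyl]-5-methoxy-2,2,6-trimethyl-4a-(phenylsulfinyl)-5,7-bis(trimethylsilyloxy)-2,3,4a,5,8,8a-hexahydro-4H-chromen-4-one F3. Its sulfinyl group and C8a hydrogen are cis, the geometry a sulfoxide syn-elimination requires. Loss of benzenesulfenic acid and MeOSiMe3 leads to 12, and the AcOH work-up gives 13.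

**Step 3.** The γ-lithiated dienolate carries a benzyloxy group β to the carbanionic carbon, so E1cB loss of benzyloxide may compete with O-silylation, and the diene would be lost to an unsaturated ester.
- Fallback, from 1, returning at 19: the bridge carbon is introduced after ring B is built. Silylation of 1 as in step 2 gives methyl (Z)-2-methyl-3-(trimethylsilyloxy)but-2-enoate F4. LiN(i-Pr)2 and Me3SiCl then give (1E)-1-methoxy-2-methyl-1,3-bis(trimethylsilyloxy)buta-1,3-diene F5, whose dienolate has no β-leaving group and whose terminus is unhindered. F5 and 9 under the conditions of step 7 should give 5,7-dihydroxy-2,2,6-trimethylchroman-4-one F6. A Mannich reaction at C8, the only free ring carbon, with dimethylmethyleneiminium iodide gives 8-[(dimethylamino)methyl]-5,7-dihydroxy-2,2,6-trimethylchroman-4-one F7. Heating F7 with 18 in dioxane expels dimethylamine to form 19, which 18 traps to give 20.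

**Step 8.** The stereocentre may erode through enolisation of the acylium ion (ketene formation) or of the AlCl3-bound aryl ketone.
- Fallback, from 15 and 14, returning at 17: the C–C bond is made with an aryllithium instead of an acylium ion. Compound 15 is converted with MeOCH2Cl and i-Pr2NEt into 1,3,5-tris(methoxymethoxy)-2-methylbenzene F8. Acid 14 is converted through 16 and MeNHOMe·HCl into (R)-N-methoxy-N,2-dimethylbutanamide F9. Lithiation of F8 with n-BuLi between two methoxymethoxy groups and addition to F9 give (R)-2-methyl-1-[2,4,6-tris(methoxymethoxy)-3-methylphenyl]butan-1-one F10; the stable tetrahedral adduct protects the α-centre. HCl in MeOH at rt then gives 17.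

**Step 9.** Site-selectivity may be incomplete, with methylation of an ortho hydroxyl or over-methylation, because the three hydroxyls differ only in acidity and hydrogen bonding.
- Fallback, from 17, returning at 18: all three hydroxyls are methylated and two methyl groups are removed under chelation control. Excess Me2SO4 and K2CO3 in refluxing acetone give (R)-2-methyl-1-(2,4,6-trimethoxy-3-methylphenyl)butan-1-one F11. BCl3 in CH2Cl2 (−78 → 0 °C) should then cleave only the two methoxy groups ortho to the carbonyl, through the boron chelate, leaving the para methoxy group of 18.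

**Step 10.** The bridge may scramble by reversible Friedel–Crafts cleavage of the new aryl–CH2 bond under acid, giving symmetrical dimers, and the ketone may slowly enolise if the ionisation needs stronger acid than planned.
- Fallback, from 13, returning at 19: 19 is generated by base instead of acid. BCl3 in CH2Cl2 at −78 °C cleaves the benzylic ether at the more stabilised carbon to give 8-(chloromethyl)-5,7-dihydroxy-2,2,6-trimethylchroman-4-one F12 (benzyl alcohol after hydrolysis of its borate). Crude F12 is added to 18 and i-Pr2NEt in THF; phenoxide-driven 1,4-elimination of chloride gives 19 under non-acidic conditions, and 18 traps it to give 20.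

## Further compounds

F1 | step 7 | 2,2-dimethyl-5-(phenylsulfanyl)-2,3-dihydro-4H-pyran-4-one | CC1(C)CC(=O)C(Sc2ccccc2)=CO1
F2 | step 7 | 2,2-dimethyl-5-(phenylsulfinyl)-2,3-dihydro-4H-pyran-4-one (racemic at sulfur) | CC1(C)CC(=O)C(S(=O)c2ccccc2)=CO1
F3 | step 7 | 8-[(benzyloxy)methyl]-5-methoxy-2,2,6-trimethyl-4a-(phenylsulfinyl)-5,7-bis(trimethylsilyloxy)-2,3,4a,5,8,8a-hexahydro-4H-chromen-4-one (racemic, cis ring fusion) | CC1(C)CC(=O)[C@@]2(S(=O)c3ccccc3)C(OC)(O[Si](C)(C)C)C(C)=C(O[Si](C)(C)C)C(COCc3ccccc3)[C@H]2O1
F4 | step 3 | methyl (Z)-2-methyl-3-(trimethylsilyloxy)but-2-enoate | COC(=O)/C(C)=C(\O[Si](C)(C)C)C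
F5 | step 3 | (1E)-1-methoxy-2-methyl-1,3-bis(trimethylsilyloxy)buta-1,3-diene | CO/C(O[Si](C)(C)C)=C(/C)C(=C)O[Si](C)(C)C
F6 | step 3 | 5,7-dihydroxy-2,2,6-trimethylchroman-4-one | Cc1c(O)cc2OC(C)(C)CC(=O)c2c1O
F7 | step 3 | 8-[(dimethylamino)methyl]-5,7-dihydroxy-2,2,6-trimethylchroman-4-one | CN(C)Cc1c(O)c(C)c(O)c2C(=O)CC(C)(C)Oc12
F8 | step 8 | 1,3,5-tris(methoxymethoxy)-2-methylbenzene | Cc1c(OCOC)cc(OCOC)cc1OCOC
F9 | step 8 | (R)-N-methoxy-N,2-dimethylbutanamide | CC[C@@H](C)C(=O)N(C)OC
F10 | step 8 | (R)-2-methyl-1-[2,4,6-tris(methoxymethoxy)-3-methylphenyl]butan-1-one | CC[C@@H](C)C(=O)c1c(OCOC)c(C)c(OCOC)cc1OCOC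
F11 | step 9 | (R)-2-methyl-1-(2,4,6-trimethoxy-3-methylphenyl)butan-1-one | CC[C@@H](C)C(=O)c1c(OC)c(C)c(OC)cc1OC
F12 | step 10 | 8-(chloromethyl)-5,7-dihydroxy-2,2,6-trimethylchroman-4-one | ClCc1c(O)c(C)c(O)c2C(=O)CC(C)(C)Oc12
A1 | alternative 1 | (R)-1-[3-{[5,7-bis(methoxymethoxy)-2,2,6-trimethyl-2H-chromen-8-yl]methyl}-2,6-dihydroxy-4-methoxy-5-methylphenyl]-2-methylbutan-1-one | CC[C@@H](C)C(=O)c1c(O)c(C)c(OC)c(Cc2c(OCOC)c(C)c(OCOC)c3C=CC(C)(C)Oc23)c1O
A2 | alternative 1 | (R)-1-[3-({2,4-bis(methoxymethoxy)-3-methyl-6-[(2-methylbut-3-yn-2-yl)oxy]phenyl}methyl)-2,6-dihydroxy-4-methoxy-5-methylphenyl]-2-methylbutan-1-one | CC[C@@H](C)C(=O)c1c(O)c(C)c(OC)c(Cc2c(OCOC)c(C)c(OCOC)cc2OC(C)(C)C#C)c1O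
A3 | alternative 2 | 5,7-bis(methoxymethoxy)-2,2,6-trimethylchroman-4-one | COCOc1cc2OC(C)(C)CC(=O)c2c(OCOC)c1C
A4 | alternative 2 | 3,5-bis(methoxymethoxy)-4-methyl-2-(trimethylsilyl)phenyl trifluoromethanesulfonate | COCOc1cc(OS(=O)(=O)C(F)(F)F)c([Si](C)(C)C)c(OCOC)c1C
A5 | alternative 2 | 3,3-dimethylacrylic acid (3-methylbut-2-enoic acid) | CC(C)=CC(=O)O
A6 | alternative 3 | 5,7-bis(benzyloxy)-8-{[2-ethoxy-6-hydroxy-5-methyl-4-(triisopropylsilyloxy)phenyl]methyl}-2,2,6-trimethylchroman-4-one | Cc1c(O)c(Cc2c(OCc3ccccc3)c(C)c(OCc3ccccc3)c3c2OC(C)(C)CC3=O)c(OCC)cc1O[Si](C(C)C)(C(C)C)C(C)C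
A7 | alternative 3 | 5,7-bis(benzyloxy)-8-[(2-ethoxy-4-oxocyclobut-2-en-1-yl)methyl]-2,2,6-trimethylchroman-4-one (racemic) | CCOC1=CC(=O)C1Cc1c(OCc2ccccc2)c(C)c(OCc2ccccc2)c2c1OC(C)(C)CC2=O
A8 | alternative 3 | triisopropyl(prop-1-yn-1-yloxy)silane | CC#CO[Si](C(C)C)(C(C)C)C(C)C
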